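**Retrosynthetic overview**
- Feature: ring C is a benzene with the ether O at C1, I at C2, Br at C4 and H at C3, C5 and C6. Its C3–C6 unit is C6–C5(Br)–C4–C3 of 5-bromo-2-pyrone, and its C1–C2 unit is an alkyne carrying the ring B oxygen and a silyl placeholder for iodine.
- Last disconnection: the ring A–O bond, by SNAr of the ring B phenol on 3,5-dibromo-2-fluorobenzaldehyde. Peracid oxidation then exchanges the formyl group for OH.
- Next: C–I back to C–SiMe3 (ipso substitution), then ring C back to an aryloxy(trimethylsilyl)acetylene plus 5-bromo-2-pyrone ([4+2], then loss of CO2).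
- The ynol ether goes back through the bromovinyl and vinyl ethers to 4,5,6-tribromoguaiacol (guaiacol + Br2). The pyrone goes back to coumalic acid.
- Ring order: ring B is bought (guaiacol), ring C is the only ring built, and ring A is bought and attached last. The target has no stereocentre.

Key step: step 7

Assumption: guaiacol, 1,2-dibromoethane, coumalic acid and 3,5-dibromo-2-fluorobenzaldehyde are taken as catalogue compounds.

**Step 1**
Reactants: 1 guaiacol (2-methoxyphenol)
Product: 2 2,3,4-tribromo-6-methoxyphenol (4,5,6-tribromoguaiacol)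
Conditions: Br2 (3.05 equiv), AcOH, 0 °C → rt
Reagents that add atoms: bromine, BrBr
Why: Electrophilic aromatic bromination: the hydroxyl group steers bromine to C4 and C6 and the methoxy group to C5, whereas C3 is meta to the hydroxyl group and stays free, so three equivalents should stop at the known 4,5,6-tribromide.

**Step 2**
Reactants: 2 2,3,4-tribromo-6-methoxyphenol; 3 1,2-dibromoethane
Product: 4 1,2,3-tribromo-4-(2-bromoethoxy)-5-methoxybenzene
Conditions: 3 (5 equiv), K2CO3 (1.5 equiv), MeCN, reflux
Reagents that add atoms: none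
Why: Williamson ether synthesis on a primary bromide, in which the acidic phenol is ionised by carbonate and the excess of 3 suppresses a second alkylation.

**Step 3**
Reactants: 4 1,2,3-tribromo-4-(2-bromoethoxy)-5-methoxybenzene
Product: 5 1,2,3-tribromo-4-(ethenyloxy)-5-methoxybenzene
Conditions: KOt-Bu (1.3 equiv), THF, 0 °C → rt
Reagents that add atoms: none
Why: E2 dehydrobromination of a 2-aryloxyethyl bromide by a hindered alkoxide, the standard two-step O-vinylation of phenols, which is fast enough at 0 °C in THF that the aryl bromides are not touched.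

**Step 4**
Reactants: 5 1,2,3-tribromo-4-(ethenyloxy)-5-methoxybenzene
Product: 7 1,2,3-tribromo-4-[(2-bromoethenyl)oxy]-5-methoxybenzene (E/Z mixture), via 1,2-dibromoethyl ether 6 (not isolated)
Conditions: Br2 (1.0 equiv), CH2Cl2, −78 °C; then DBU (1.5 equiv), −78 °C → rt
Reagents that add atoms: bromine, BrBr
Why: Electrophilic addition of bromine to the enol ether double bond, which is far more nucleophilic than the deactivated ring B, followed by amidine-induced E2 loss of the labile bromide next to oxygen, the bromination–dehydrobromination sequence known for enol ethers and glycals; the alkene geometry does not matter because both isomers lead to the same alkyne.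

**Step 5**
Reactants: 7 1,2,3-tribromo-4-[(2-bromoethenyl)oxy]-5-methoxybenzene
Product: 10 [(2,3,4-tribromo-6-methoxyphenoxy)ethynyl]trimethylsilane, via terminal ynol ether 8 (not isolated), via lithium acetylide 9 (not isolated)
Conditions: LiN(SiMe3)2 (2.5 equiv), THF, −78 → 0 °C; then Me3SiCl (1.5 equiv), −78 °C → rt; pH 7 work-up, Et3N-washed silica
Reagents that add atoms: chlorotrimethylsilane, C[Si](C)(C)Cl
Why: β-Elimination of HBr from a 2-halovinyl ether (the classical entry to aryloxyacetylenes), deprotonation of the acidic alkyne C–H and C-silylation of the acetylide, run with a hindered silazide instead of an alkyllithium or LiN(i-Pr)2 because this base neither exchanges aryl bromine for lithium nor metalates the ring B C–H at low temperature.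

**Step 6**
Reactants: 11 coumalic acid (2-oxo-2H-pyran-5-carboxylic acid)
Product: 12 5-bromo-2H-pyran-2-one
Conditions: NBS (1.05 equiv), LiOAc (0.2 equiv), aq MeCN, rt
Reagents that add atoms: N-bromosuccinimide, O=C1CCC(=O)N1Br
Why: Hunsdiecker-type bromodecarboxylation with NBS and catalytic LiOAc: electrophilic bromine attacks C5, the β-carbon of the ring enol ether, at the carboxyl-bearing position and CO2 leaves, while limiting NBS to one equivalent holds back the slower second bromination at C3.

**Step 7**
Reactants: 10 [(2,3,4-tribromo-6-methoxyphenoxy)ethynyl]trimethylsilane; 12 5-bromo-2H-pyran-2-one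
Product: 14 [5-bromo-2-(2,3,4-tribromo-6-methoxyphenoxy)phenyl]trimethylsilane, via bicyclic lactone 13 (not isolated)
Conditions: 12 (2 equiv), BHT and 2,6-di-tert-butylpyridine (each cat.), mesitylene, sealed tube, 160 °C
Reagents that add atoms: none
Why: Proposed new method: the aryloxy oxygen raises the HOMO of the alkyne in 10 and puts its largest coefficient on the silyl-bearing carbon, so 10 should add across C3 and C6 of the electron-poor diene 12 in an asynchronous inverse-electron-demand Diels–Alder reaction, and the strained lactone-bridged adduct 13 should expel CO2 by retro-[4+2] at the same temperature. The closest known reactions are the thermal benzannulations of 2-pyrones, bromo-2-pyrones among them, with silyl-, boryl- and amino-substituted alkynes, and the cycloadditions of 12 with enol ethers; an aryloxy(silyl)acetylene has not been shown as the two-carbon partner. Ring C is closed by intermolecular [4+2] cycloaddition that forms the bonds pyrone C6–C(Si) and pyrone C3–C(OAr), and loss of the O1–C2 bridge makes the closure irreversible. The two bridgehead stereocentres of racemic 13 vanish on aromatisation, so no stereocontrol is needed. The step needs regioselectivity: C6 is the far end of the vinylogous acceptor system of the pyrone, where enol ethers and ketene acetals are known to bond through their nucleophilic carbon, and the positive charge building on the other alkyne carbon is stabilised by oxygen and by the β-silyl effect alike, so both substituents of 10 act in the same sense and place O para and Si meta to Br. Compound 10 has no C–H β to oxygen in its O-substituent, so the retro-ene fragmentation to a ketene that limits alkyl ynol ethers is closed, and the silyl cap suppresses the polymerisation typical of terminal aryloxyacetylenes.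

**Step 8**
Reactants: 14 [5-bromo-2-(2,3,4-tribromo-6-methoxyphenoxy)phenyl]trimethylsilane
Product: 15 1,2,3-tribromo-4-(4-bromo-2-iodophenoxy)-5-methoxybenzene
Conditions: ICl (1.1 equiv), CH2Cl2, 0 °C
Reagents that add atoms: iodine monochloride, ClI
Why: Ipso-iododesilylation (electrophilic aromatic substitution at the C–Si carbon): attack ortho to the aryloxy donor gives a cation stabilised by the β-silyl effect, which outruns any C–H iodination, and the exchange is placed before step 9 because BBr3 would attack the aryl–silicon bond.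

**Step 9**
Reactants: 15 1,2,3-tribromo-4-(4-bromo-2-iodophenoxy)-5-methoxybenzene
Product: 17 3,4,5-tribromo-2-(4-bromo-2-iodophenoxy)phenol, via aryloxydibromoborane 16 (not isolated)
Conditions: BBr3 (2 equiv), CH2Cl2, −78 °C → rt; then H2O
Reagents that add atoms: none
Why: Lewis acid cleavage of an aryl methyl ether with BBr3 (SN2 attack of bromide on the methyl group of the boron-complexed ether), to which the diaryl ether, C–Br and C–I bonds are inert.

**Step 10**
Reactants: 17 3,4,5-tribromo-2-(4-bromo-2-iodophenoxy)phenol; 18 3,5-dibromo-2-fluorobenzaldehyde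
Product: 19 3,5-dibromo-2-[3,4,5-tribromo-2-(4-bromo-2-iodophenoxy)phenoxy]benzaldehyde
Conditions: Cs2CO3 (1.5 equiv), DMF, 60 °C
Reagents that add atoms: none
Why: SNAr by addition–elimination at the C–F carbon, the only halogen-bearing position ortho or para to the formyl group, using the ring B oxygen that has only one ortho substituent; the moderate temperature is chosen so that this oxygen does not turn on the C–I carbon of ring C.

**Step 11**
Reactants: 19 3,5-dibromo-2-[3,4,5-tribromo-2-(4-bromo-2-iodophenoxy)phenoxy]benzaldehyde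
Product: 21 bromoiesol B, 3,5-dibromo-2-[3,4,5-tribromo-2-(4-bromo-2-iodophenoxy)phenoxy]phenol, via aryl formate 20 (not isolated)
Conditions: mCPBA (2 equiv), CH2Cl2, reflux; then MeOH, HCl (cat.), rt
Reagents that add atoms: 3-chloroperoxybenzoic acid, O=C(OO)c1cccc(Cl)c1
Why: Baeyer–Villiger oxidation of an aryl aldehyde (the peracid form of the Dakin reaction): in the Criegee adduct the ring A carbon, pushed by the ortho aryloxy oxygen, migrates in preference to hydride, as is known for brominated 2-aryloxybenzaldehydes, acid methanolysis then frees the phenol without base, and a thiosulfate wash returns any over-oxidised iodine to the aryl iodide.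

**Compound list**
1 | guaiacol | COc1ccccc1O | starting material
2 | 2,3,4-tribromo-6-methoxyphenol | COc1cc(Br)c(Br)c(Br)c1O | intermediate
3 | 1,2-dibromoethane | BrCCBr | starting material
4 | 1,2,3-tribromo-4-(2-bromoethoxy)-5-methoxybenzene | COc1cc(Br)c(Br)c(Br)c1OCCBr | intermediate
5 | 1,2,3-tribromo-4-(ethenyloxy)-5-methoxybenzene | COc1cc(Br)c(Br)c(Br)c1OC=C | intermediate
6 | 1,2,3-tribromo-4-(1,2-dibromoethoxy)-5-methoxybenzene (racemic, not isolated) | COc1cc(Br)c(Br)c(Br)c1OC(Br)CBr | intermediate
7 | 1,2,3-tribromo-4-[(2-bromoethenyl)oxy]-5-methoxybenzene (E/Z mixture) | COc1cc(Br)c(Br)c(Br)c1OC=CBr | intermediate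
8 | 1,2,3-tribromo-4-(ethynyloxy)-5-methoxybenzene (not isolated) | COc1cc(Br)c(Br)c(Br)c1OC#C | intermediate
9 | lithium (2,3,4-tribromo-6-methoxyphenoxy)acetylide (not isolated) | COc1cc(Br)c(Br)c(Br)c1OC#C[Li] | intermediate
10 | [(2,3,4-tribromo-6-methoxyphenoxy)ethynyl]trimethylsilane | COc1cc(Br)c(Br)c(Br)c1OC#C[Si](C)(C)C | intermediate
11 | coumalic acid | O=C(O)c1ccc(=O)oc1 | starting material
12 | 5-bromo-2H-pyran-2-one | O=c1ccc(Br)co1 | intermediate
13 | 7-bromo-5-(2,3,4-tribromo-6-methoxyphenoxy)-6-(trimethylsilyl)-2-oxabicyclo[2.2.2]octa-5,7-dien-3-one (racemic, not isolated) | O=C1OC2C(Br)=CC1C(Oc3c(OC)cc(Br)c(Br)c3Br)=C2[Si](C)(C)C | intermediate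
14 | [5-bromo-2-(2,3,4-tribromo-6-methoxyphenoxy)phenyl]trimethylsilane | COc1cc(Br)c(Br)c(Br)c1Oc1ccc(Br)cc1[Si](C)(C)C | intermediate
15 | 1,2,3-tribromo-4-(4-bromo-2-iodophenoxy)-5-methoxybenzene | COc1cc(Br)c(Br)c(Br)c1Oc1ccc(Br)cc1I | intermediate
16 | dibromo[3,4,5-tribromo-2-(4-bromo-2-iodophenoxy)phenoxy]borane (not isolated) | BrB(Br)Oc1cc(Br)c(Br)c(Br)c1Oc1ccc(Br)cc1I | intermediate
17 | 3,4,5-tribromo-2-(4-bromo-2-iodophenoxy)phenol | Oc1cc(Br)c(Br)c(Br)c1Oc1ccc(Br)cc1I | intermediate
18 | 3,5-dibromo-2-fluorobenzaldehyde | O=Cc1cc(Br)cc(Br)c1F | starting material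
19 | 3,5-dibromo-2-[3,4,5-tribromo-2-(4-bromo-2-iodophenoxy)phenoxy]benzaldehyde | O=Cc1cc(Br)cc(Br)c1Oc1cc(Br)c(Br)c(Br)c1Oc1ccc(Br)cc1I | intermediate
20 | 3,5-dibromo-2-[3,4,5-tribromo-2-(4-bromo-2-iodophenoxy)phenoxy]phenyl formate (not isolated) | O=COc1cc(Br)cc(Br)c1Oc1cc(Br)c(Br)c(Br)c1Oc1ccc(Br)cc1I | intermediate
21 | bromoiesol B | Oc1cc(Br)cc(Br)c1Oc1cc(Br)c(Br)c(Br)c1Oc1ccc(Br)cc1I | target

**Step count**
Total: 11 steps.
Longest linear sequence: 10 steps (1 → 2 → 4 → 5 → 7 → 10 → 14 → 15 → 17 → 19 → 21). Step 6 is a one-step side branch.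

**Steps most likely to fail**

1. **Step 7.**
- What may go wrong: the tribromoaryl group drains electron density from the ynol oxygen, so the cycloaddition may lag behind thermal self-consumption of both partners. The bulk of the silyl group may also erode the regiocontrol.
- Fallback: known chemistry, with ring C taken from a bought arene. It sets out from 2 and comes back at 15.
- Phenol 2 is arylated by SNAr with 4-bromo-1-fluoro-2-nitrobenzene (K2CO3, DMF, 80 °C) to 1,2,3-tribromo-4-(4-bromo-2-nitrophenoxy)-5-methoxybenzene F1.
- The nitro group is reduced with Fe powder and NH4Cl in aqueous EtOH to 5-bromo-2-(2,3,4-tribromo-6-methoxyphenoxy)aniline F2.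
- Diazotisation (NaNO2, H2SO4, AcOH, 0 °C) gives 5-bromo-2-(2,3,4-tribromo-6-methoxyphenoxy)benzenediazonium hydrogensulfate F3, and KI (Sandmeyer-type iodination) then gives 15.
- Both positions of ring B next to the ether oxygen are substituted, so the diazonium carbon has no C–H to cyclise onto.

2. **Step 5.**
- What may go wrong: in the E-configured part of 7, H and Br are syn, so loss of HBr may be slow with a silazide base. Forcing it by warming invites metalation of the lone ring B C–H with migration of bromine, and polymerisation of the unsilylated alkyne.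
- Fallback: the vinyl bromide is replaced by a vinyl triflate made from an aldehyde, and silicon is put on without a metal base. It sets out from 2 and comes back at 10.
- Alkylation of 2 with 2-bromo-1,1-diethoxyethane (K2CO3, DMF, 100 °C) gives 1,2,3-tribromo-4-(2,2-diethoxyethoxy)-5-methoxybenzene F4.
- Aqueous HCl in THF frees (2,3,4-tribromo-6-methoxyphenoxy)acetaldehyde F5.
- Tf2O with 2,6-di-tert-butyl-4-methylpyridine in CH2Cl2 gives 2-(2,3,4-tribromo-6-methoxyphenoxy)ethenyl trifluoromethanesulfonate F6.
- KOt-Bu in THF at −78 °C eliminates triflate to give 8. This is silylated in solution with N,O-bis(trimethylsilyl)acetamide and catalytic tetramethylammonium pivalate in MeCN to 10.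

3. **Step 10.**
- What may go wrong: the fluoride is flanked by CHO and Br, so substitution may be slow. That gives the ring B phenoxide time to close onto the C–I carbon of ring C (dioxin-type ring closure) or to shuffle aryl groups by Smiles migration.
- Fallback: the polarity of ring A is changed to a diaryliodonium salt, the usual way to crowded polybrominated diaryl ethers. This also bypasses step 11. It sets out from 17 and comes back at 21.
- Commercial 2,4-dibromo-6-methoxyaniline is diazotised (NaNO2, H2SO4, 0 °C) to 2,4-dibromo-6-methoxybenzenediazonium hydrogensulfate F7. KI converts this to 1,5-dibromo-2-iodo-3-methoxybenzene F8.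
- mCPBA and TsOH·H2O in MeCN oxidise it to 1,5-dibromo-2-[hydroxy(tosyloxy)iodo]-3-methoxybenzene F9.
- In the same flask 1,3,5-trimethoxybenzene captures F9 as (2,4-dibromo-6-methoxyphenyl)(2,4,6-trimethoxyphenyl)iodonium tosylate F10.
- Phenol 17 is O-arylated with it (K2CO3, MeCN, 40 °C; metal-free ligand coupling at iodine, in which the electron-rich trimethoxyphenyl group stays on iodine). This gives bromoiesol B methyl ether F11.
- BBr3 in CH2Cl2, through the aryloxydibromoborane F12, then water, gives 21.

**Further compounds**
F1 | step 7 | 1,2,3-tribromo-4-(4-bromo-2-nitrophenoxy)-5-methoxybenzene | COc1cc(Br)c(Br)c(Br)c1Oc1ccc(Br)cc1[N+](=O)[O-]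
F2 | step 7 | 5-bromo-2-(2,3,4-tribromo-6-methoxyphenoxy)aniline | COc1cc(Br)c(Br)c(Br)c1Oc1ccc(Br)cc1N
F3 | step 7 | 5-bromo-2-(2,3,4-tribromo-6-methoxyphenoxy)benzenediazonium hydrogensulfate | COc1cc(Br)c(Br)c(Br)c1Oc1ccc(Br)cc1[N+]#N.OS(=O)(=O)[O-]
F4 | step 5 | 1,2,3-tribromo-4-(2,2-diethoxyethoxy)-5-methoxybenzene | CCOC(COc1c(OC)cc(Br)c(Br)c1Br)OCC
F5 | step 5 | (2,3,4-tribromo-6-methoxyphenoxy)acetaldehyde | COc1cc(Br)c(Br)c(Br)c1OCC=O
F6 | step 5 | 2-(2,3,4-tribromo-6-methoxyphenoxy)ethenyl trifluoromethanesulfonate (E/Z mixture) | COc1cc(Br)c(Br)c(Br)c1OC=COS(=O)(=O)C(F)(F)F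
F7 | step 10 | 2,4-dibromo-6-methoxybenzenediazonium hydrogensulfate | COc1cc(Br)cc(Br)c1[N+]#N.OS(=O)(=O)[O-]
F8 | step 10 | 1,5-dibromo-2-iodo-3-methoxybenzene | COc1cc(Br)cc(Br)c1I
F9 | step 10 | 1,5-dibromo-2-[hydroxy(tosyloxy)iodo]-3-methoxybenzene | COc1cc(Br)cc(Br)c1I(O)OS(=O)(=O)c1ccc(C)cc1
F10 | step 10 | (2,4-dibromo-6-methoxyphenyl)(2,4,6-trimethoxyphenyl)iodonium tosylate | COc1cc(Br)cc(Br)c1[I+]c1c(OC)cc(OC)cc1OC.Cc1ccc(cc1)S(=O)(=O)[O-]
F11 | step 10 | bromoiesol B methyl ether, 1,5-dibromo-3-methoxy-2-[3,4,5-tribromo-2-(4-bromo-2-iodophenoxy)phenoxy]benzene | COc1cc(Br)cc(Br)c1Oc1cc(Br)c(Br)c(Br)c1Oc1ccc(Br)cc1I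
F12 | step 10 | dibromo{3,5-dibromo-2-[3,4,5-tribromo-2-(4-bromo-2-iodophenoxy)phenoxy]phenoxy}borane | BrB(Br)Oc1cc(Br)cc(Br)c1Oc1cc(Br)c(Br)c(Br)c1Oc1ccc(Br)cc1I
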